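The synthesis rests on disconnecting C9–C10, the central bond of the cis,cis-diene C8=C9–C10=C1 that joins the alkylidene carbon of the butenolide ring to the methyl-bearing alkene of the ten-membered ring; the key step exploits exactly this diene. A Stille coupling of an (E)-iodomethylene butenolide (iodine on C9) with a (Z)-alkenylstannane (tin on C10) should form this bond and close the carbocycle in one operation with both alkene geometries retained. The seco precursor 34 carries the C6 methacrylate, the C2 acetate and silyl ethers on O4 and O13. Because an alkenylstannane does not survive iodolactonisation, the iodide is made first and the stannylalkenyl unit (C1, C10, C14) is added last to a C2 aldehyde.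

Key step: step 23

Remark: germacrane numbering of the target is used for every intermediate (ring C1–C10; butenolide C7, C8, C11, C12; C13 = CH2O on C11; C14 = methyl on C10; C15 = methyl on C4); TBS = tert-butyldimethylsilyl, TES = triethylsilyl, PMB = 4-methoxybenzyl; O4 is carried as a TES ether through the key step, an added spectator group that falls in the last step.

Step 1
Reactants: 1 (S)-(2,2-dimethyl-1,3-dioxolan-4-yl)methyl 4-methylbenzenesulfonate; 2 lithium acetylide ethylenediamine complex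
Product: 3 (4R)-2,2-dimethyl-4-(prop-2-yn-1-yl)-1,3-dioxolane
Conditions: LiC≡CH·H2NCH2CH2NH2, DMSO, 10 °C to rt
Reagents that add atoms: none
Why: SN2 alkylation of the acetylide by the primary tosylate should leave the dioxolane stereocentre untouched, so C6 takes its R configuration from the chiral pool.

Step 2
Reactants: 3 (4R)-2,2-dimethyl-4-(prop-2-yn-1-yl)-1,3-dioxolane
Product: 6 (E)-4-[(4R)-2,2-dimethyl-1,3-dioxolan-4-yl]-3-methylbut-2-en-1-ol, via alkenylalane 4 (not isolated), via lithium alkenylalanate 5 (not isolated)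
Conditions: Me3Al, Cp2ZrCl2 (cat.), CH2Cl2, 0 °C to rt; n-BuLi, THF, −78 °C; (CH2O)n, −78 °C to rt
Reagents that add atoms: trimethylaluminium, C[Al](C)C; formaldehyde (from paraformaldehyde), C=O
Why: Negishi zirconium-catalysed syn-carboalumination puts methyl (C15) on the internal and aluminium on the terminal alkyne carbon, and the alanate should add to formaldehyde with retention to give the E allylic alcohol with C2 in place.

Step 3
Reactants: 6 (E)-4-[(4R)-2,2-dimethyl-1,3-dioxolan-4-yl]-3-methylbut-2-en-1-ol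
Product: 7 [(2R,3R)-3-{[(4R)-2,2-dimethyl-1,3-dioxolan-4-yl]methyl}-3-methyloxiran-2-yl]methanol
Conditions: Ti(OiPr)4 (10 mol %), D-(−)-diethyl tartrate (12 mol %), t-BuOOH, 4 Å molecular sieves, CH2Cl2, −20 °C
Reagents that add atoms: tert-butyl hydroperoxide, CC(C)(C)OO
Why: Sharpless asymmetric epoxidation of the E trisubstituted allylic alcohol is reagent-controlled, and the D-(−)-tartrate should deliver oxygen to the face that gives the 2R,3R epoxide, which fixes C4 as S.

Step 4
Reactants: 7 [(2R,3R)-3-{[(4R)-2,2-dimethyl-1,3-dioxolan-4-yl]methyl}-3-methyloxiran-2-yl]methanol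
Product: 8 (3S)-4-[(4R)-2,2-dimethyl-1,3-dioxolan-4-yl]-3-methylbutane-1,3-diol
Conditions: NaAlH2(OCH2CH2OCH3)2, THF, 0 °C to rt
Reagents that add atoms: none
Why: In this hydroxyl-directed reductive epoxide opening the alkoxyaluminate should deliver hydride to the secondary epoxide carbon C3, so the tertiary C4–O bond and its configuration are kept and the 1,3-diol results.

Step 5
Reactants: 8 (3S)-4-[(4R)-2,2-dimethyl-1,3-dioxolan-4-yl]-3-methylbutane-1,3-diol
Product: 9 (2S)-1-[(4R)-2,2-dimethyl-1,3-dioxolan-4-yl]-4-(PMB-oxy)-2-methylbutan-2-ol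
Conditions: NaH (1 equiv), 4-MeOC6H4CH2Cl, Bu4NI (cat.), THF/DMF, 0 °C
Reagents that add atoms: 4-methoxybenzyl chloride, COc1ccc(CCl)cc1
Why: Williamson etherification should occur at the primary alkoxide (O2) only, because the tertiary C4 hydroxyl is too hindered to be benzylated.

Step 6
Reactants: 9 (2S)-1-[(4R)-2,2-dimethyl-1,3-dioxolan-4-yl]-4-(PMB-oxy)-2-methylbutan-2-ol
Product: 10 (2R,4S)-6-(PMB-oxy)-4-methylhexane-1,2,4-triol
Conditions: AcOH/H2O (4:1), rt
Reagents that add atoms: none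
Why: Acid-catalysed acetal hydrolysis frees the C6/C7 diol, and the PMB ether and the tertiary alcohol are stable to aqueous acetic acid.

Step 7
Reactants: 10 (2R,4S)-6-(PMB-oxy)-4-methylhexane-1,2,4-triol
Product: 11 (2R,4S)-6-(PMB-oxy)-4-methyl-1,2,4-tris(triethylsilyloxy)hexane
Conditions: Et3SiOTf (3.5 equiv), 2,6-lutidine, CH2Cl2, −78 °C to rt
Reagents that add atoms: triethylsilyl trifluoromethanesulfonate, CC[Si](CC)(CC)OS(=O)(=O)C(F)(F)F
Why: Silylation with the silyl triflate is reactive enough to cap the primary, the secondary and the hindered tertiary hydroxyl in one operation.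

Step 8
Reactants: 11 (2R,4S)-6-(PMB-oxy)-4-methyl-1,2,4-tris(triethylsilyloxy)hexane
Product: 12 (2R,4S)-6-(PMB-oxy)-4-methyl-2,4-bis(triethylsilyloxy)hexanal
Conditions: (COCl)2, DMSO, CH2Cl2, −78 to −30 °C; Et3N, −78 °C to rt
Reagents that add atoms: none
Why: Under Swern oxidation conditions the chlorosulfonium salt should cleave only the unhindered primary TES ether and oxidise it in the same flask to the C7 aldehyde, leaving the secondary and tertiary silyl ethers and C6 intact.

Step 9
Reactants: 13 methyl 3-hydroxypropanoate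
Product: 14 methyl 3-(tert-butyldimethylsilyloxy)propanoate
Conditions: t-BuMe2SiCl, imidazole, DMF, rt
Reagents that add atoms: tert-butyldimethylsilyl chloride, CC(C)(C)[Si](C)(C)Cl
Why: Standard silylation of a primary alcohol with the silyl chloride and imidazole protects the future O13.

Step 10
Reactants: 12 (2R,4S)-6-(PMB-oxy)-4-methyl-2,4-bis(triethylsilyloxy)hexanal; 14 methyl 3-(tert-butyldimethylsilyloxy)propanoate
Product: 16 methyl (4R,6S)-2-[(TBS-oxy)methyl]-3-hydroxy-8-(PMB-oxy)-6-methyl-4,6-bis(TES-oxy)octanoate (epimers at C7 and C11), via lithium enolate 15 (not isolated)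
Conditions: LiN(iPr)2, THF, −78 °C; then 12, −78 °C; AcOH quench at −78 °C
Reagents that add atoms: none
Why: Aldol addition of the ester lithium enolate to the α-silyloxy aldehyde at −78 °C should join C7 to C11 before β-elimination or silyl migration sets in, and the two new stereocentres need no control because steps 11 and 12 remove them.

Step 11
Reactants: 16 methyl (4R,6S)-2-[(TBS-oxy)methyl]-3-hydroxy-8-(PMB-oxy)-6-methyl-4,6-bis(TES-oxy)octanoate
Product: 17 methyl (4R,6S)-2-[(TBS-oxy)methyl]-8-(PMB-oxy)-6-methyl-3-oxo-4,6-bis(TES-oxy)octanoate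
Conditions: Dess–Martin periodinane, NaHCO3, CH2Cl2, rt
Reagents that add atoms: none
Why: Dess–Martin oxidation converts the secondary alcohol into the β-keto ester under buffered conditions that should not epimerise C6.

Step 12
Reactants: 17 methyl (4R,6S)-2-[(TBS-oxy)methyl]-8-(PMB-oxy)-6-methyl-3-oxo-4,6-bis(TES-oxy)octanoate
Product: 19 methyl (2Z,4R,6S)-2-[(TBS-oxy)methyl]-8-(PMB-oxy)-6-methyl-4,6-bis(TES-oxy)-3-(trifluoromethylsulfonyloxy)oct-2-enoate, via sodium enolate 18 (not isolated)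
Conditions: NaH, THF/toluene, 0 °C; PhNTf2, 0 °C to rt
Reagents that add atoms: N-phenylbis(trifluoromethanesulfonimide), O=S(=O)(N(c1ccccc1)S(=O)(=O)C(F)(F)F)C(F)(F)F
Why: O-Sulfonylation of the sodium enolate, held in the chelated U-shape by the ester carbonyl, should give the enol triflate with the triflate cis to the ester (Z), the geometry that later allows lactonisation.

Step 13
Reactants: 19 methyl (2Z,4R,6S)-2-[(TBS-oxy)methyl]-8-(PMB-oxy)-6-methyl-4,6-bis(TES-oxy)-3-(trifluoromethylsulfonyloxy)oct-2-enoate; 20 ethynyltrimethylsilane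
Product: 21 methyl (2E,4R,6S)-2-[(TBS-oxy)methyl]-8-(PMB-oxy)-6-methyl-4,6-bis(TES-oxy)-3-[(trimethylsilyl)ethynyl]oct-2-enoate (alkyne cis to the ester)
Conditions: PdCl2(PPh3)2 (5 mol %), CuI (10 mol %), i-Pr2NH, THF, rt
Reagents that add atoms: none
Why: Sonogashira coupling of the enol triflate with the terminal alkyne should install C8 and C9 with retention of the alkene geometry.

Step 14
Reactants: 21 methyl (2E,4R,6S)-2-[(TBS-oxy)methyl]-8-(PMB-oxy)-6-methyl-4,6-bis(TES-oxy)-3-[(trimethylsilyl)ethynyl]oct-2-enoate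
Product: 22 (2E,4R,6S)-2-[(TBS-oxy)methyl]-3-ethynyl-8-(PMB-oxy)-6-methyl-4,6-bis(TES-oxy)oct-2-enoic acid
Conditions: LiOH, THF/MeOH/H2O, rt; then dilute HCl to pH 4, 0 °C
Reagents that add atoms: lithium hydroxide, [Li+].[OH-]
Why: Saponification of the methyl ester by hydroxide also removes the alkynyl trimethylsilyl group (protodesilylation), while the alkyl silyl ethers and the PMB ether are stable to base.

Step 15
Reactants: 22 (2E,4R,6S)-2-[(TBS-oxy)methyl]-3-ethynyl-8-(PMB-oxy)-6-methyl-4,6-bis(TES-oxy)oct-2-enoic acid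
Product: 23 (5E)-3-[(TBS-oxy)methyl]-5-(iodomethylidene)-4-[(1R,3S)-5-(PMB-oxy)-3-methyl-1,3-bis(TES-oxy)pentyl]furan-2(5H)-one
Conditions: I2, NaHCO3, MeCN, rt, dark
Reagents that add atoms: iodine, II
Why: In this iodolactonisation the carboxylate should attack the iodine-activated terminal alkyne at its internal carbon C8 in a 5-exo-dig anti addition, which puts iodine on C9 trans to the ring oxygen (E).

Step 16
Reactants: 23 (5E)-3-[(TBS-oxy)methyl]-5-(iodomethylidene)-4-[(1R,3S)-5-(PMB-oxy)-3-methyl-1,3-bis(TES-oxy)pentyl]furan-2(5H)-one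
Product: 24 (5E)-3-[(TBS-oxy)methyl]-4-[(1R,3S)-1-hydroxy-5-(PMB-oxy)-3-methyl-3-(TES-oxy)pentyl]-5-(iodomethylidene)furan-2(5H)-one
Conditions: HF·pyridine, pyridine, THF, −10 to 0 °C
Reagents that add atoms: none
Why: Fluoride-mediated desilylation should be selective for the secondary TES ether at C6, whose oxygen is the best leaving group and the least shielded, over the tertiary TES ether and the bulkier primary TBS ether.

Step 17
Reactants: 24 (5E)-3-[(TBS-oxy)methyl]-4-[(1R,3S)-1-hydroxy-5-(PMB-oxy)-3-methyl-3-(TES-oxy)pentyl]-5-(iodomethylidene)furan-2(5H)-one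
Product: 25 (1R,3S)-1-[(2E)-4-[(TBS-oxy)methyl]-2-(iodomethylidene)-5-oxo-2,5-dihydrofuran-3-yl]-5-(PMB-oxy)-3-methyl-3-(TES-oxy)pentyl 2-methylprop-2-enoate
Conditions: methacryloyl chloride, i-Pr2NEt, DMAP (cat.), CH2Cl2, 0 °C
Reagents that add atoms: methacryloyl chloride, C=C(C)C(Cl)=O
Why: Acylation of the secondary alcohol with the acid chloride under amine base installs the C6 methacrylate without touching the silyl-protected tertiary oxygen.

Step 18
Reactants: 25 (1R,3S)-1-[(2E)-4-[(TBS-oxy)methyl]-2-(iodomethylidene)-5-oxo-2,5-dihydrofuran-3-yl]-5-(PMB-oxy)-3-methyl-3-(TES-oxy)pentyl 2-methylprop-2-enoate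
Product: 26 (1R,3S)-1-[(2E)-4-[(TBS-oxy)methyl]-2-(iodomethylidene)-5-oxo-2,5-dihydrofuran-3-yl]-5-hydroxy-3-methyl-3-(TES-oxy)pentyl 2-methylprop-2-enoate
Conditions: DDQ, CH2Cl2/pH 7 buffer, 0 °C to rt
Reagents that add atoms: none
Why: Oxidative cleavage of the PMB ether by DDQ runs through a benzylic oxocarbenium ion that water hydrolyses, and it should leave silyl ethers, esters and the alkenyl iodide alone.

Step 19
Reactants: 26 (1R,3S)-1-[(2E)-4-[(TBS-oxy)methyl]-2-(iodomethylidene)-5-oxo-2,5-dihydrofuran-3-yl]-5-hydroxy-3-methyl-3-(TES-oxy)pentyl 2-methylprop-2-enoate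
Product: 27 (1R,3R)-1-[(2E)-4-[(TBS-oxy)methyl]-2-(iodomethylidene)-5-oxo-2,5-dihydrofuran-3-yl]-3-methyl-5-oxo-3-(TES-oxy)pentyl 2-methylprop-2-enoate (C4 unchanged in space; the descriptor changes by priority only)
Conditions: Dess–Martin periodinane, NaHCO3, CH2Cl2, 0 °C to rt
Reagents that add atoms: none
Why: Dess–Martin oxidation of the primary alcohol gives the C2 aldehyde under buffered conditions that the iodide, the esters and the silyl ethers tolerate.

Step 20
Reactants: 28 propyne; 29 hexamethylditin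
Product: 30 (Z)-1,2-bis(trimethylstannyl)prop-1-ene
Conditions: Pd(PPh3)4 (2 mol %), THF, 65 °C, sealed vessel
Reagents that add atoms: none
Why: Palladium-catalysed distannylation of a terminal alkyne is a syn addition of the tin–tin bond and should give the Z bis-stannane.

Step 21
Reactants: 27 (1R,3R)-1-[(2E)-4-[(TBS-oxy)methyl]-2-(iodomethylidene)-5-oxo-2,5-dihydrofuran-3-yl]-3-methyl-5-oxo-3-(TES-oxy)pentyl 2-methylprop-2-enoate; 30 (Z)-1,2-bis(trimethylstannyl)prop-1-ene
Product: 33 (1R,3S,5S,6Z)-1-[(2E)-4-[(TBS-oxy)methyl]-2-(iodomethylidene)-5-oxo-2,5-dihydrofuran-3-yl]-5-hydroxy-3-methyl-3-(TES-oxy)-7-(trimethylstannyl)oct-6-en-1-yl 2-methylprop-2-enoate, via alkenyllithium 31 (not isolated), via alkenylzinc 32 (not isolated)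
Conditions: 30, MeLi, THF, −78 °C; ZnBr2, −78 to 0 °C; Me2Zn, Et2NCH2CH2NEt2, (+)-MIB [(2R)-3-exo-morpholinoisoborneol] (10 mol %), toluene, −20 °C; then 27, −20 to 0 °C
Reagents that add atoms: none
Why: Tin–lithium exchange should occur at the less hindered terminal tin with retention, and after transmetalation the catalytic enantioselective alkenylzinc addition (amino-alcohol zinc catalyst) should deliver the alkenyl group to the Re face of the aldehyde, setting C2 as S while esters and the alkenyl iodide are inert to zinc.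

Step 22
Reactants: 33 (1R,3S,5S,6Z)-1-[(2E)-4-[(TBS-oxy)methyl]-2-(iodomethylidene)-5-oxo-2,5-dihydrofuran-3-yl]-5-hydroxy-3-methyl-3-(TES-oxy)-7-(trimethylstannyl)oct-6-en-1-yl 2-methylprop-2-enoate
Product: 34 (1R,3S,5S,6Z)-5-acetoxy-1-[(2E)-4-[(TBS-oxy)methyl]-2-(iodomethylidene)-5-oxo-2,5-dihydrofuran-3-yl]-3-methyl-3-(TES-oxy)-7-(trimethylstannyl)oct-6-en-1-yl 2-methylprop-2-enoate (seco iodide–stannane)
Conditions: Ac2O, pyridine, DMAP (cat.), CH2Cl2, 0 °C
Reagents that add atoms: acetic anhydride, CC(=O)OC(C)=O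
Why: Acetylation of the secondary allylic alcohol with acetic anhydride and pyridine gives the C2 acetate, and the alkenylstannane is stable to these non-acidic conditions.

Step 23
Reactants: 34 seco iodide–stannane
Product: 35 (2S,4S,6R)-2-acetoxy-6-(methacryloyloxy)-13-(TBS-oxy)-4-(TES-oxy)germacra-1(10),7(11),8-trien-12,8-olide (1(10)Z; C8=C9 cis in the ring)
Conditions: Pd(PPh3)4 (10 mol %), copper thiophene-2-carboxylate CuO2CC4H3S (1.5 equiv), [NBu4][Ph2PO2] (2 equiv), DMF, rt, 1 mM, slow addition of 34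
Reagents that add atoms: none
Why: Zerovalent palladium should insert into the C9–I bond with retention, while copper thiophene-2-carboxylate takes the (Z)-alkenyl group from tin (the phosphinate traps the trimethyltin cation irreversibly) and passes it to palladium, and reductive elimination then joins C9 to C10. The closest known reaction type is the intramolecular Stille coupling of an alkenyl iodide with an alkenylstannane that gives macrocyclic 1,3-dienes. The ten-membered carbocycle is closed end to end through an eleven-membered palladacycle, so that both alkenes of the new diene are endocyclic. No stereocentre is formed; the step needs retention of both alkene geometries and ring closure in preference to oligomerisation. Retention is inherent in oxidative addition, transmetalation and reductive elimination at sp2 carbon, and the cis arrangement at C8=C9 and C1=C10, the rigid butenolide and the fully substituted C4 turn the two termini toward each other under high dilution. The nearly neutral conditions at room temperature should leave the allylic acetate, the methacrylate and the dienyl lactone untouched.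

Step 24
Reactants: 35 (2S,4S,6R)-2-acetoxy-6-(methacryloyloxy)-13-(TBS-oxy)-4-(TES-oxy)germacra-1(10),7(11),8-trien-12,8-olide
Product: 36 CNP0246543.1, (2S,4S,6R)-2-acetoxy-4,13-dihydroxy-6-(methacryloyloxy)germacra-1(10),7(11),8-trien-12,8-olide
Conditions: HF·pyridine, pyridine, THF, 0 °C to rt
Reagents that add atoms: none
Why: Fluoride-mediated desilylation with buffered HF–pyridine should remove the primary TBS ether at O13 and the tertiary TES ether at O4 without hydrolysing the acetate, the methacrylate or the dienyl lactone.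

Compound list

1 | (S)-(2,2-dimethyl-1,3-dioxolan-4-yl)methyl 4-methylbenzenesulfonate | Cc1ccc(cc1)S(=O)(=O)OC[C@@H]1COC(C)(C)O1 | starting material
2 | lithium acetylide ethylenediamine complex | [Li]C#C.NCCN | starting material
3 | (4R)-2,2-dimethyl-4-(prop-2-yn-1-yl)-1,3-dioxolane | C#CC[C@@H]1COC(C)(C)O1 | intermediate
4 | dimethyl{(E)-3-[(4R)-2,2-dimethyl-1,3-dioxolan-4-yl]-2-methylprop-1-en-1-yl}alane | C[Al](C)/C=C(C)/C[C@@H]1COC(C)(C)O1 | intermediate (not isolated)
5 | lithium butyl(dimethyl){(E)-3-[(4R)-2,2-dimethyl-1,3-dioxolan-4-yl]-2-methylprop-1-en-1-yl}alanate | [Li+].CCCC[Al-](C)(C)/C=C(C)/C[C@@H]1COC(C)(C)O1 | intermediate (not isolated)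
6 | (E)-4-[(4R)-2,2-dimethyl-1,3-dioxolan-4-yl]-3-methylbut-2-en-1-ol | OC/C=C(C)/C[C@@H]1COC(C)(C)O1 | intermediate
7 | [(2R,3R)-3-{[(4R)-2,2-dimethyl-1,3-dioxolan-4-yl]methyl}-3-methyloxiran-2-yl]methanol | OC[C@H]1O[C@]1(C)C[C@@H]2COC(C)(C)O2 | intermediate
8 | (3S)-4-[(4R)-2,2-dimethyl-1,3-dioxolan-4-yl]-3-methylbutane-1,3-diol | OCC[C@](C)(O)C[C@@H]1COC(C)(C)O1 | intermediate
9 | (2S)-1-[(4R)-2,2-dimethyl-1,3-dioxolan-4-yl]-4-[(4-methoxybenzyl)oxy]-2-methylbutan-2-ol | COc1ccc(COCC[C@](C)(O)C[C@@H]2COC(C)(C)O2)cc1 | intermediate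
10 | (2R,4S)-6-[(4-methoxybenzyl)oxy]-4-methylhexane-1,2,4-triol | COc1ccc(COCC[C@](C)(O)C[C@@H](O)CO)cc1 | intermediate
11 | (2R,4S)-6-[(4-methoxybenzyl)oxy]-4-methyl-1,2,4-tris(triethylsilyloxy)hexane | COc1ccc(COCC[C@](C)(O[Si](CC)(CC)CC)C[C@@H](O[Si](CC)(CC)CC)CO[Si](CC)(CC)CC)cc1 | intermediate
12 | (2R,4S)-6-[(4-methoxybenzyl)oxy]-4-methyl-2,4-bis(triethylsilyloxy)hexanal | COc1ccc(COCC[C@](C)(O[Si](CC)(CC)CC)C[C@@H](O[Si](CC)(CC)CC)C=O)cc1 | intermediate
13 | methyl 3-hydroxypropanoate | COC(=O)CCO | starting material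
14 | methyl 3-(tert-butyldimethylsilyloxy)propanoate | COC(=O)CCO[Si](C)(C)C(C)(C)C | intermediate
15 | lithium enolate of 14 | COC(O[Li])=CCO[Si](C)(C)C(C)(C)C | intermediate (not isolated)
16 | methyl (4R,6S)-2-[(TBS-oxy)methyl]-3-hydroxy-8-(PMB-oxy)-6-methyl-4,6-bis(TES-oxy)octanoate, epimers at C7 and C11 | COc1ccc(COCC[C@](C)(O[Si](CC)(CC)CC)C[C@@H](O[Si](CC)(CC)CC)C(O)C(CO[Si](C)(C)C(C)(C)C)C(=O)OC)cc1 | intermediate
17 | methyl (4R,6S)-2-[(TBS-oxy)methyl]-8-(PMB-oxy)-6-methyl-3-oxo-4,6-bis(TES-oxy)octanoate | COc1ccc(COCC[C@](C)(O[Si](CC)(CC)CC)C[C@@H](O[Si](CC)(CC)CC)C(=O)C(CO[Si](C)(C)C(C)(C)C)C(=O)OC)cc1 | intermediate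
18 | sodium (Z)-enolate of 17 | COc1ccc(COCC[C@](C)(O[Si](CC)(CC)CC)C[C@@H](O[Si](CC)(CC)CC)/C(O[Na])=C(\CO[Si](C)(C)C(C)(C)C)C(=O)OC)cc1 | intermediate (not isolated)
19 | methyl (2Z,4R,6S)-2-[(TBS-oxy)methyl]-8-(PMB-oxy)-6-methyl-4,6-bis(TES-oxy)-3-(trifluoromethylsulfonyloxy)oct-2-enoate | COc1ccc(COCC[C@](C)(O[Si](CC)(CC)CC)C[C@@H](O[Si](CC)(CC)CC)/C(OS(=O)(=O)C(F)(F)F)=C(\CO[Si](C)(C)C(C)(C)C)C(=O)OC)cc1 | intermediate
20 | ethynyltrimethylsilane | C#C[Si](C)(C)C | starting material
21 | methyl (2E,4R,6S)-2-[(TBS-oxy)methyl]-8-(PMB-oxy)-6-methyl-4,6-bis(TES-oxy)-3-[(trimethylsilyl)ethynyl]oct-2-enoate | COc1ccc(COCC[C@](C)(O[Si](CC)(CC)CC)C[C@@H](O[Si](CC)(CC)CC)/C(C#C[Si](C)(C)C)=C(\CO[Si](C)(C)C(C)(C)C)C(=O)OC)cc1 | intermediate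
22 | (2E,4R,6S)-2-[(TBS-oxy)methyl]-3-ethynyl-8-(PMB-oxy)-6-methyl-4,6-bis(TES-oxy)oct-2-enoic acid | COc1ccc(COCC[C@](C)(O[Si](CC)(CC)CC)C[C@@H](O[Si](CC)(CC)CC)/C(C#C)=C(\CO[Si](C)(C)C(C)(C)C)C(=O)O)cc1 | intermediate
23 | (5E)-3-[(TBS-oxy)methyl]-5-(iodomethylidene)-4-[(1R,3S)-5-(PMB-oxy)-3-methyl-1,3-bis(TES-oxy)pentyl]furan-2(5H)-one | I/C=C1/OC(=O)C(CO[Si](C)(C)C(C)(C)C)=C1[C@H](O[Si](CC)(CC)CC)C[C@@](C)(O[Si](CC)(CC)CC)CCOCc1ccc(OC)cc1 | intermediate
24 | (5E)-3-[(TBS-oxy)methyl]-4-[(1R,3S)-1-hydroxy-5-(PMB-oxy)-3-methyl-3-(TES-oxy)pentyl]-5-(iodomethylidene)furan-2(5H)-one | I/C=C1/OC(=O)C(CO[Si](C)(C)C(C)(C)C)=C1[C@H](O)C[C@@](C)(O[Si](CC)(CC)CC)CCOCc1ccc(OC)cc1 | intermediate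
25 | C6 methacrylate of 24 (C2 as PMB ether) | I/C=C1/OC(=O)C(CO[Si](C)(C)C(C)(C)C)=C1[C@H](OC(=O)C(C)=C)C[C@@](C)(O[Si](CC)(CC)CC)CCOCc1ccc(OC)cc1 | intermediate
26 | C2 primary alcohol (C6 methacrylate, O4 TES, O13 TBS, C9 iodide) | I/C=C1/OC(=O)C(CO[Si](C)(C)C(C)(C)C)=C1[C@H](OC(=O)C(C)=C)C[C@@](C)(O[Si](CC)(CC)CC)CCO | intermediate
27 | C2 aldehyde (C6 methacrylate, O4 TES, O13 TBS, C9 iodide) | I/C=C1/OC(=O)C(CO[Si](C)(C)C(C)(C)C)=C1[C@H](OC(=O)C(C)=C)C[C@@](C)(O[Si](CC)(CC)CC)CC=O | intermediate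
28 | propyne | CC#C | starting material
29 | hexamethylditin | C[Sn](C)(C)[Sn](C)(C)C | starting material
30 | (Z)-1,2-bis(trimethylstannyl)prop-1-ene | C[Sn](C)(C)/C=C(C)\[Sn](C)(C)C | intermediate
31 | [(Z)-2-(trimethylstannyl)prop-1-en-1-yl]lithium | [Li]/C=C(C)\[Sn](C)(C)C | intermediate (not isolated)
32 | methyl[(Z)-2-(trimethylstannyl)prop-1-en-1-yl]zinc | C[Zn]/C=C(C)\[Sn](C)(C)C | intermediate (not isolated)
33 | (2S)-allylic alcohol: C9 iodide, (Z)-C10 trimethylstannane, C6 methacrylate, O4 TES, O13 TBS | I/C=C1/OC(=O)C(CO[Si](C)(C)C(C)(C)C)=C1[C@H](OC(=O)C(C)=C)C[C@@](C)(O[Si](CC)(CC)CC)C[C@H](O)/C=C(C)\[Sn](C)(C)C | intermediate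
34 | seco iodide–stannane: C2 acetate of 33 | I/C=C1/OC(=O)C(CO[Si](C)(C)C(C)(C)C)=C1[C@H](OC(=O)C(C)=C)C[C@@](C)(O[Si](CC)(CC)CC)C[C@H](OC(C)=O)/C=C(C)\[Sn](C)(C)C | intermediate
35 | 13-O-TBS-4-O-TES ether of the target | C=C(C)C(=O)O[C@@H]1C[C@@](C)(O[Si](CC)(CC)CC)C[C@H](OC(C)=O)/C=C(C)\C=C2\OC(=O)C(CO[Si](C)(C)C(C)(C)C)=C21 | intermediate
36 | CNP0246543.1, (2S,4S,6R)-2-acetoxy-4,13-dihydroxy-6-(methacryloyloxy)germacra-1(10),7(11),8-trien-12,8-olide | C=C(C)C(=O)O[C@@H]1C[C@@](C)(O)C[C@H](OC(C)=O)/C=C(C)\C=C2\OC(=O)C(CO)=C21 | target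

Total step count: 24 steps. Longest linear sequence: 22 steps (steps 1–8, 10–19, 21–24).

Steps most likely to fail

Step 23. Oligomerisation may outrun closure of the strained ten-membered ring, tin-to-copper transfer at the α-methyl alkenylstannane may be too slow so that protodestannylation takes over, or palladium may ionise the allylic acetate. The fallback closes the ring without tin and without palladium. Starting from 34, iodine in CH2Cl2 at 0 °C should exchange tin for iodine with retention to give the bis(alkenyl iodide) F1. An Ullmann-type reductive coupling of the two alkenyl iodides with an excess of copper thiophene-2-carboxylate in N-methylpyrrolidone at room temperature under high dilution should then give 35, where the route is rejoined.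

Step 21. Catalyst control may be eroded by unselective background addition promoted by lithium salts, or alkenyl transfer may be too slow and methyl transfer may compete. The fallback sets C2 by reduction. Starting from 27, addition of the same alkenylzinc reagent without the chiral ligand should give the C2-epimeric alcohols F2. MnO2 in CH2Cl2 should oxidise the allylic alcohol to the enone F3. Corey–Bakshi–Shibata reduction with the (R)-oxazaborolidine and catecholborane at −78 °C, the alkenyl group acting as the large substituent, should return the 2S alcohol 33.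

Step 12. Geometric control may be lost if sulfonylation goes through the non-chelated enolate, which puts the leaving group trans to the ester and makes lactonisation impossible. The fallback starts from 17 and uses p-toluenesulfonyl chloride, N-methylimidazole and LiOH, a sulfonylation in which lithium chelation holds the sulfonate cis to the ester, to give the Z enol tosylate F4. Sonogashira coupling of F4 with 20 under the conditions of step 13 should then give 21.

Further compounds

F1 | step 23 | bis(alkenyl iodide): 34 with iodine in place of the trimethylstannyl group, Z | I/C=C1/OC(=O)C(CO[Si](C)(C)C(C)(C)C)=C1[C@H](OC(=O)C(C)=C)C[C@@](C)(O[Si](CC)(CC)CC)C[C@H](OC(C)=O)/C=C(C)\I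
F2 | step 21 | C2-epimeric mixture of allylic alcohol 33 | I/C=C1/OC(=O)C(CO[Si](C)(C)C(C)(C)C)=C1[C@H](OC(=O)C(C)=C)C[C@@](C)(O[Si](CC)(CC)CC)CC(O)/C=C(C)\[Sn](C)(C)C
F3 | step 21 | C2 enone, (Z)-β-trimethylstannyl | I/C=C1/OC(=O)C(CO[Si](C)(C)C(C)(C)C)=C1[C@H](OC(=O)C(C)=C)C[C@@](C)(O[Si](CC)(CC)CC)CC(=O)/C=C(C)\[Sn](C)(C)C
F4 | step 12 | (Z)-enol tosylate of 17 (tosylate cis to the ester) | COc1ccc(COCC[C@](C)(O[Si](CC)(CC)CC)C[C@@H](O[Si](CC)(CC)CC)/C(OS(=O)(=O)c2ccc(C)cc2)=C(\CO[Si](C)(C)C(C)(C)C)C(=O)OC)cc1
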